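Start from a small charge, 0.25 M of each substrate against 1.00 M of partner, and follow one substrate molecule to its fork: product, or the leak through achiral form.

| setting | winter | dawn | summer | flask |
|---|---|---|---|---|
| left-handed substrate | 0.17 M | 0.38 M | 0.25 M | 0.25 M |
| right-handed substrate | 0.17 M | 0.38 M | 0.25 M | 0.25 M |
| partner | 1 M | 1 M | 2 M | 1.00 M |
| remark | run made earlier | run made earlier | run made earlier |  |
| time |  |  |  | 2.5 d |

- winter (time / h: left-handed product / %, right-handed product / %, left-handed substrate / %): 3.00: 4, 1, 46; 5.00: 1, 0, 47; 8.00: 3, 4, 46; 12.0: 3, 1, 43; 20.0: 7, 3, 41; 40.0: 10, 5, 33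
- dawn (time / h: left-handed product / %, right-handed product / %, left-handed substrate / %): 2.50: 0, 1, 47; 8.00: 5, 2, 44; 12.0: 4, 0, 44; 20.0: 5, 2, 43; 30.0: 7, 5, 38; 40.0: 10, 6, 37
- summer (time / h: left-handed product / %, right-handed product / %, left-handed substrate / %): 3.00: 0, 2, 50; 5.00: 4, 3, 47; 10.0: 5, 3, 42; 20.0: 8, 6, 36; 40.0: 14, 8, 33

(readings scatter by 1.5 percentage points)

- partner is single-handed; left-handed substrate and right-handed substrate are mirror images of each other, charged as a racemate, each of them at the stated concentration
- what has gone into achiral form counts as reacted
- an excess is the difference of the two amounts in percent of their sum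
- an excess is below zero if the other one leads
- the handed part of partner does not stay in what it makes, so the products of the two hands are mirror images too

- excess of left-handed product over right-handed product in the product at 3.0 h
- excess of left-handed product over right-handed product in the product at 2.5 d
- part of the left-handed substrate and right-handed substrate charged together that has reacted at 2.5 d

Take winter and dawn, the runs with the flask's partner charge, at 40.0 h. Averaged, left-handed substrate reads 35.0%, left-handed product 10.0% and right-handed product 5.50%, a read excess of 29.0%. Carry that reading to the flask for both asked times.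

Double the left-handed loss: by this reading, 30.0% of the charge has reacted in those runs. Product over the remainder is 1.07. Extended as a pseudo-first-order loss, this gives an estimate of 41.4% reacted in the flask at 2.5 d.

The weak link is the doubling, since right-handed substrate is not among the readings. Reforge it: let right-handed substrate lose its product plus the left-handed leak, which gives 25.5%. Take the middle, 27.8%. The fork odds, product made per unit of other reacted material at 1.00 M partner, are then 1.27. Summer at 40.0 h, reckoned by doubling, reads 1.83 at 2 M partner against 1.07 for winter and dawn, whose substrate charges lie on either side of summer's; as an estimate, scale the odds with partner. Commit to 38.7% reacted in the flask at 2.5 d.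

The forecast says 27% early, 23% late and 38% reacted, noting that “the excess looks steady through 40 h”.

The flask gives 36.5%, 23.5% and 34.5%.

    partner + left-handed substrate → left-handed product (k = 2.20 × 10⁻⁶ L mol⁻¹ s⁻¹)
    partner + right-handed substrate → right-handed product (k = 1.00 × 10⁻⁶ L mol⁻¹ s⁻¹)
    left-handed substrate ⇌ achiral form (K = 0.0460, k = 1.10 × 10⁻⁴ s⁻¹)
    right-handed substrate ⇌ achiral form (K = 0.0460, k = 1.10 × 10⁻⁴ s⁻¹)
    achiral form → waste (k = 3.60 × 10⁻⁵ s⁻¹)
    2 partner → self-condensation product (k = 2.10 × 10⁻⁶ L mol⁻¹ s⁻¹)
    left-handed product ⇌ right-handed product (k = 1.90 × 10⁻⁶ s⁻¹)

Watch the excess: the relaxation half-life of the products, 2.11 d for both ways together, is shorter than the 2.5 d run. The flask's excess falls from 36.5% at 3.0 h to 23.5% at 2.5 d. Product over waste plus achiral form in the flask at 2.50 d is 1.22, beside the odds of 1.27. For a neighbour flask charged with 0.60 M partner, the odds scale to 0.762; that neighbour flask computes to 0.803 at 2.5 d, with 29.4% reacted.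

The readings come from a simulation from invented constants, and the scatter is random.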